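**Retrosynthetic overview**

1. Germacranolide numbering is used (ring C1–C10, methylene lactone C11–C13, methyls C14/C15). The last step is O‑acetylation at C3; the ten‑membered carbocycle is opened at C3–C4.
2. Enabling feature: the acetoxy carbinol C3 is bonded to C4, the methyl‑bearing sp2 carbon of the Z C4=C5 ring olefin (an in‑ring allylic alcohol). That olefin holds C3 and C6 cis and the cis C1/C10 oxirane is a second turn, so a C3 aldehyde and a (Z)‑C4 iodoalkene (two electrophilic carbons) can be joined by Ni/Cr polarity reversal (intramolecular Nozaki–Hiyama–Kishi).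
3. Seco‑aldehyde ⇐ Shi epoxidation of the Z C1=C10 olefin (oxirane) ⇐ cis‑fused α‑methylene‑γ‑butyrolactone from indium Barbier/lactonisation of (Z)‑3‑iodobut‑2‑enal (C4–C6, C15) with a (Z)‑2‑(bromomethyl)enoate.
4. Bromide ⇐ Baylis–Hillman/SN2′ bromination of an α‑silyloxy aldehyde ⇐ Cu‑catalysed opening of methyl (R)‑glycidate (C7–C9, source of C8) by a Z‑alkenyl metal from a Stork–Zhao iodo‑olefination (C1–C3, C10, C14).
5. Ring order: γ‑lactone (step 9), oxirane (step 12), ten‑membered carbocycle (step 15, last).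

Key step: step 15

Remark: the SMILES is read as (1R,3S,4Z,6S,7R,8R,10S), i.e. a cis‑fused 12,6‑lactone (H6/H7 cis), a cis 1,10‑oxirane (C2 and C9 cis) and a 4Z olefin.
Remark: 3‑[(4‑methoxybenzyl)oxy]propanal is taken as purchasable (otherwise one oxidation from the commercial alcohol).

**Route**

Step 1
Reactants: 1 3‑[(4‑methoxybenzyl)oxy]propanal
Product: 2 1‑({[(3Z)‑4‑iodopent‑3‑en‑1‑yl]oxy}methyl)‑4‑methoxybenzene
Conditions: EtPPh3I, n‑BuLi, THF, 0 °C; I2, −78 °C; NaHMDS, −20 °C; then 1, −78 °C → rt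
Reagents that add atoms: ethyltriphenylphosphonium iodide CC[P+](c1ccccc1)(c1ccccc1)c1ccccc1.[I-]; iodine II
Why: Stork–Zhao olefination with the α‑iodo ylide gives the (Z)‑2‑iodoalk‑2‑ene (iodine cis to the chain) under kinetic Wittig control.

Step 2
Reactants: 2 (Z)‑alkenyl iodide; 3 methyl (2R)‑oxirane‑2‑carboxylate (methyl (R)‑glycidate)
Product: 6 methyl (2R,4Z)‑2‑hydroxy‑7‑[(4‑methoxybenzyl)oxy]‑4‑methylhept‑4‑enoate, via alkenyllithium 4 (not isolated), via alkenylmagnesium bromide 5 (not isolated)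
Conditions: t‑BuLi (2.1 equiv), Et2O, −78 °C; MgBr2·OEt2; CuBr·SMe2 (10 mol%), THF; then 3, −78 → −30 °C
Reagents that add atoms: none
Why: iodine–lithium exchange and transmetallation retain the olefin geometry, and the copper‑catalysed Grignard opens the glycidic ester by SN2 attack at its unsubstituted C3 (a known route to α‑hydroxy esters), so the epoxide stereocentre becomes C8 unchanged.

Step 3
Reactants: 6 α‑hydroxy ester
Product: 7 methyl (2R,4Z)‑2‑[(tert‑butyldimethylsilyl)oxy]‑7‑[(4‑methoxybenzyl)oxy]‑4‑methylhept‑4‑enoate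
Conditions: TBSCl, imidazole, DMF, rt
Reagents that add atoms: tert‑butyldimethylsilyl chloride CC(C)(C)[Si](C)(C)Cl
Why: standard silylation masks the C8 hydroxyl so that it can later neither lactonise nor chelate the metal in the Barbier step.

Step 4
Reactants: 7 silyloxy ester
Product: 8 (2R,4Z)‑2‑[(tert‑butyldimethylsilyl)oxy]‑7‑[(4‑methoxybenzyl)oxy]‑4‑methylhept‑4‑enal
Conditions: DIBAL‑H, CH2Cl2, −78 °C; MeOH, Rochelle salt
Reagents that add atoms: none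
Why: DIBAL‑H half‑reduction of an α‑silyloxy ester stops at the aldehyde because the tetrahedral aluminium hemiacetal is stable at −78 °C.

Step 5
Reactants: 8 α‑silyloxy aldehyde
Product: 9 methyl (4R,6Z)‑4‑[(tert‑butyldimethylsilyl)oxy]‑3‑hydroxy‑9‑[(4‑methoxybenzyl)oxy]‑6‑methyl‑2‑methylidenenon‑6‑enoate (C3 epimer mixture)
Conditions: methyl acrylate (excess), DABCO, MeOH (cat.), rt
Reagents that add atoms: methyl acrylate C=CC(=O)OC
Why: Morita–Baylis–Hillman reaction of an activated α‑oxy aldehyde; the new carbinol centre is erased in the next step.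

Step 6
Reactants: 9 Baylis–Hillman alcohol
Product: 10 methyl (2Z,4R,6Z)‑2‑(bromomethyl)‑4‑[(tert‑butyldimethylsilyl)oxy]‑9‑[(4‑methoxybenzyl)oxy]‑6‑methylnona‑2,6‑dienoate
Conditions: NBS, Me2S, CH2Cl2, 0 °C (premixed), then 9, 0 °C → rt
Reagents that add atoms: N‑bromosuccinimide O=C1CCC(=O)N1Br
Why: Corey–Kim‑type activation followed by SN2′ attack of bromide converts Baylis–Hillman alcohols into the favoured (Z)‑2‑(bromomethyl)alk‑2‑enoates (ester trans to the γ‑substituent).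

Step 7
Reactants: 11 but‑2‑yn‑1‑ol
Product: 12 (2Z)‑3‑iodobut‑2‑en‑1‑ol
Conditions: Red‑Al, THF, 0 °C → rt; then I2, −78 °C
Reagents that add atoms: iodine II
Why: hydroxyl‑directed trans‑hydroalumination of the propargylic alcohol places aluminium at C3, and iodinolysis with retention gives the Z iodoalkene (iodine cis to CH2OH).

Step 8
Reactants: 12 (Z)‑iodoallylic alcohol
Product: 13 (2Z)‑3‑iodobut‑2‑enal
Conditions: MnO2, CH2Cl2, rt, dark; used directly
Reagents that add atoms: none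
Why: neutral allylic oxidation with MnO2 leaves the Z β‑iodoenal geometry untouched.

Step 9
Reactants: 10 allylic bromide; 13 (Z)‑3‑iodobut‑2‑enal
Product: 15 (4S,5R)‑4‑[(1R,3Z)‑1‑[(tert‑butyldimethylsilyl)oxy]‑6‑[(4‑methoxybenzyl)oxy]‑3‑methylhex‑3‑en‑1‑yl]‑5‑[(1Z)‑2‑iodoprop‑1‑en‑1‑yl]‑3‑methylideneoxolan‑2‑one, via syn hydroxy ester 14 (not isolated)
Conditions: In powder, THF/H2O (1:1), rt; then p‑TsOH·H2O (cat.), CH2Cl2, rt
Reagents that add atoms: none
Why: indium Barbier allylation of a (Z)‑2‑(alkoxycarbonyl)allyl bromide goes through a closed chair with the γ‑substituent axial and gives the syn adduct (hence the cis lactone after acid lactonisation), while the C8 centre sets the face: 1,3‑allylic strain puts C8–H in the olefin plane and the aldehyde adds anti to the C9 methylene with the silyloxy group outside.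

Step 10
Reactants: 15 lactone silyl ether
Product: 16 (4R,5R)‑4‑[(1R,3Z)‑1‑hydroxy‑6‑[(4‑methoxybenzyl)oxy]‑3‑methylhex‑3‑en‑1‑yl]‑5‑[(1Z)‑2‑iodoprop‑1‑en‑1‑yl]‑3‑methylideneoxolan‑2‑one
Conditions: HF·pyridine, pyridine, THF, 0 °C → rt
Reagents that add atoms: none
Why: buffered HF·pyridine cleaves the secondary TBS ether without base, so the freed C8 hydroxyl should not translactonise and the PMB ether and methylene lactone survive.

Step 11
Reactants: 16 C8 alcohol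
Product: 17 (1R,3Z)‑1‑[(2R,3R)‑2‑[(1Z)‑2‑iodoprop‑1‑en‑1‑yl]‑4‑methylidene‑5‑oxooxolan‑3‑yl]‑6‑[(4‑methoxybenzyl)oxy]‑3‑methylhex‑3‑en‑1‑yl 2‑methylprop‑2‑enoate
Conditions: methacrylic anhydride, Et3N, DMAP (cat.), CH2Cl2, 0 °C → rt
Reagents that add atoms: methacrylic anhydride C=C(C)C(=O)OC(=O)C(C)=C
Why: DMAP‑catalysed acylation of the secondary alcohol proceeds with retention at C8 under conditions too mild for translactonisation.

Step 12
Reactants: 17 methacrylate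
Product: 18 (1R)‑1‑[(2R,3R)‑2‑[(1Z)‑2‑iodoprop‑1‑en‑1‑yl]‑4‑methylidene‑5‑oxooxolan‑3‑yl]‑2‑[(2S,3R)‑3‑{2‑[(4‑methoxybenzyl)oxy]ethyl}‑2‑methyloxiran‑2‑yl]ethyl 2‑methylprop‑2‑enoate
Conditions: D‑fructose‑derived Shi ketone (0.3 equiv), Oxone, K2CO3, Bu4NHSO4, aq. Na2B4O7/EDTA, MeCN/DMM, 0 °C
Reagents that add atoms: Oxone (potassium peroxymonosulfate) [K+].[O-]S(=O)(=O)OO
Why: Shi epoxidation: the chiral dioxirane attacks only the electron‑rich C1=C10 olefin through the spiro transition state, giving R at the CH carbon (C1) and, from the Z olefin, the cis oxirane (1R,10S) under reagent control; the acrylates and the iodoalkene are too electron‑poor to react.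

Step 13
Reactants: 18 epoxide PMB ether
Product: 19 (1R)‑2‑[(2S,3R)‑3‑(2‑hydroxyethyl)‑2‑methyloxiran‑2‑yl]‑1‑[(2R,3R)‑2‑[(1Z)‑2‑iodoprop‑1‑en‑1‑yl]‑4‑methylidene‑5‑oxooxolan‑3‑yl]ethyl 2‑methylprop‑2‑enoate
Conditions: DDQ, CH2Cl2/pH 7 buffer, 0 °C
Reagents that add atoms: none
Why: oxidative PMB cleavage (benzylic hydride abstraction, hydrolysis of the oxocarbenium ion) under buffered conditions that keep the trisubstituted epoxide intact.

Step 14
Reactants: 19 primary alcohol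
Product: 20 (1R)‑1‑[(2R,3R)‑2‑[(1Z)‑2‑iodoprop‑1‑en‑1‑yl]‑4‑methylidene‑5‑oxooxolan‑3‑yl]‑2‑[(2S,3R)‑2‑methyl‑3‑(2‑oxoethyl)oxiran‑2‑yl]ethyl 2‑methylprop‑2‑enoate
Conditions: Dess–Martin periodinane, NaHCO3, CH2Cl2, 0 °C; crude used at once
Reagents that add atoms: none
Why: Dess–Martin oxidation under bicarbonate buffering gives the β,γ‑epoxy aldehyde without a base strong enough to trigger β‑elimination of the epoxide.

Step 15
Reactants: 20 seco‑aldehyde
Product: 22 (1R,3S,4Z,6S,7R,8R,10S)‑1,10‑epoxy‑3‑hydroxy‑8‑(2‑methylprop‑2‑enoyloxy)germacra‑4,11(13)‑dien‑12,6‑olide, via alkenylchromium dichloride 21 (not isolated)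
Conditions: CrCl2 (excess), NiCl2 (cat.), DMSO/THF, rt, slow addition, ca. 2 mM
Reagents that add atoms: none
Why: Ni(0) inserts into the C4–I bond with retention, the alkenyl group passes to Cr(III), and the alkenylchromium adds to the Cr‑bound C3 aldehyde, so two electrophilic carbons are joined by reductive polarity reversal. The closest known reaction type is the intramolecular Nozaki–Hiyama–Kishi alkenyl iodide–aldehyde cyclisation used to close medium and large carbocyclic allylic alcohols. The ten‑membered carbocycle closes in a 10‑exo‑trig mode by C3–C4 bond formation, with the lactone and oxirane as spectators. The new C3 centre is set by 1,3‑allylic strain across the Z olefin together with the tether: the aldehyde hydrogen must point inward toward C6–H, the C2 chain must leave on the same olefin face as C7 because the short cis‑epoxide bridge cannot span both faces, and the Cr‑bound oxygen therefore ends on the opposite face, which is 3S. The step needs chemoselectivity for the aldehyde over the lactone, both acrylate esters and the epoxide (alkenylchromium reagents add only to aldehydes) and retention of the Z geometry (stereoretentive oxidative addition and transmetallation); high dilution suppresses dimerisation.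

Step 16
Reactants: 22 macrocyclic allylic alcohol
Product: 23 target, (1R,3S,4Z,6S,7R,8R,10S)‑3‑acetoxy‑1,10‑epoxy‑8‑(2‑methylprop‑2‑enoyloxy)germacra‑4,11(13)‑dien‑12,6‑olide (CNP0267696.1)
Conditions: Ac2O, pyridine, DMAP (cat.), CH2Cl2, 0 °C → rt
Reagents that add atoms: acetic anhydride CC(=O)OC(C)=O
Why: DMAP‑catalysed acetylation of the secondary allylic alcohol occurs at oxygen with retention at C3.

**Compound list**

1 | 3‑[(4‑methoxybenzyl)oxy]propanal | O=CCCOCc1ccc(OC)cc1 | starting material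
2 | 1‑({[(3Z)‑4‑iodopent‑3‑en‑1‑yl]oxy}methyl)‑4‑methoxybenzene | I/C(C)=C\CCOCc1ccc(OC)cc1 | intermediate
3 | methyl (2R)‑oxirane‑2‑carboxylate | COC(=O)[C@H]1CO1 | starting material
4 | (Z)‑alkenyllithium from 2 | [Li]/C(C)=C\CCOCc1ccc(OC)cc1 | intermediate
5 | (Z)‑alkenylmagnesium bromide from 2 | Br[Mg]/C(C)=C\CCOCc1ccc(OC)cc1 | intermediate
6 | methyl (2R,4Z)‑2‑hydroxy‑7‑[(4‑methoxybenzyl)oxy]‑4‑methylhept‑4‑enoate | COC(=O)[C@H](O)C/C(C)=C\CCOCc1ccc(OC)cc1 | intermediate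
7 | methyl (2R,4Z)‑2‑[(tert‑butyldimethylsilyl)oxy]‑7‑[(4‑methoxybenzyl)oxy]‑4‑methylhept‑4‑enoate | COC(=O)[C@H](O[Si](C)(C)C(C)(C)C)C/C(C)=C\CCOCc1ccc(OC)cc1 | intermediate
8 | (2R,4Z)‑2‑[(tert‑butyldimethylsilyl)oxy]‑7‑[(4‑methoxybenzyl)oxy]‑4‑methylhept‑4‑enal | O=C[C@H](O[Si](C)(C)C(C)(C)C)C/C(C)=C\CCOCc1ccc(OC)cc1 | intermediate
9 | methyl (4R,6Z)‑4‑[(tert‑butyldimethylsilyl)oxy]‑3‑hydroxy‑9‑[(4‑methoxybenzyl)oxy]‑6‑methyl‑2‑methylidenenon‑6‑enoate (C3 epimers) | C=C(C(=O)OC)C(O)[C@H](O[Si](C)(C)C(C)(C)C)C/C(C)=C\CCOCc1ccc(OC)cc1 | intermediate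
10 | methyl (2Z,4R,6Z)‑2‑(bromomethyl)‑4‑[(tert‑butyldimethylsilyl)oxy]‑9‑[(4‑methoxybenzyl)oxy]‑6‑methylnona‑2,6‑dienoate | BrC/C(C(=O)OC)=C\[C@H](O[Si](C)(C)C(C)(C)C)C/C(C)=C\CCOCc1ccc(OC)cc1 | intermediate
11 | but‑2‑yn‑1‑ol | CC#CCO | starting material
12 | (2Z)‑3‑iodobut‑2‑en‑1‑ol | I/C(C)=C\CO | intermediate
13 | (2Z)‑3‑iodobut‑2‑enal | I/C(C)=C\C=O | intermediate
14 | methyl (3S,4R,6Z)‑4‑[(tert‑butyldimethylsilyl)oxy]‑3‑[(1R,2Z)‑1‑hydroxy‑3‑iodobut‑2‑en‑1‑yl]‑9‑[(4‑methoxybenzyl)oxy]‑6‑methyl‑2‑methylidenenon‑6‑enoate | I/C(C)=C\[C@H](O)[C@H](C(=C)C(=O)OC)[C@H](O[Si](C)(C)C(C)(C)C)C/C(C)=C\CCOCc1ccc(OC)cc1 | intermediate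
15 | (4S,5R)‑4‑[(1R,3Z)‑1‑[(tert‑butyldimethylsilyl)oxy]‑6‑[(4‑methoxybenzyl)oxy]‑3‑methylhex‑3‑en‑1‑yl]‑5‑[(1Z)‑2‑iodoprop‑1‑en‑1‑yl]‑3‑methylideneoxolan‑2‑one | I/C(C)=C\[C@@H]1OC(=O)C(=C)[C@@H]1[C@H](O[Si](C)(C)C(C)(C)C)C/C(C)=C\CCOCc2ccc(OC)cc2 | intermediate
16 | (4R,5R)‑4‑[(1R,3Z)‑1‑hydroxy‑6‑[(4‑methoxybenzyl)oxy]‑3‑methylhex‑3‑en‑1‑yl]‑5‑[(1Z)‑2‑iodoprop‑1‑en‑1‑yl]‑3‑methylideneoxolan‑2‑one | I/C(C)=C\[C@@H]1OC(=O)C(=C)[C@@H]1[C@H](O)C/C(C)=C\CCOCc2ccc(OC)cc2 | intermediate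
17 | (1R,3Z)‑1‑[(2R,3R)‑2‑[(1Z)‑2‑iodoprop‑1‑en‑1‑yl]‑4‑methylidene‑5‑oxooxolan‑3‑yl]‑6‑[(4‑methoxybenzyl)oxy]‑3‑methylhex‑3‑en‑1‑yl 2‑methylprop‑2‑enoate | I/C(C)=C\[C@@H]1OC(=O)C(=C)[C@@H]1[C@H](OC(=O)C(C)=C)C/C(C)=C\CCOCc2ccc(OC)cc2 | intermediate
18 | (1R)‑1‑[(2R,3R)‑2‑[(1Z)‑2‑iodoprop‑1‑en‑1‑yl]‑4‑methylidene‑5‑oxooxolan‑3‑yl]‑2‑[(2S,3R)‑3‑{2‑[(4‑methoxybenzyl)oxy]ethyl}‑2‑methyloxiran‑2‑yl]ethyl 2‑methylprop‑2‑enoate | I/C(C)=C\[C@@H]1OC(=O)C(=C)[C@@H]1[C@H](OC(=O)C(C)=C)C[C@]2(C)O[C@@H]2CCOCc3ccc(OC)cc3 | intermediate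
19 | (1R)‑2‑[(2S,3R)‑3‑(2‑hydroxyethyl)‑2‑methyloxiran‑2‑yl]‑1‑[(2R,3R)‑2‑[(1Z)‑2‑iodoprop‑1‑en‑1‑yl]‑4‑methylidene‑5‑oxooxolan‑3‑yl]ethyl 2‑methylprop‑2‑enoate | I/C(C)=C\[C@@H]1OC(=O)C(=C)[C@@H]1[C@H](OC(=O)C(C)=C)C[C@]2(C)O[C@@H]2CCO | intermediate
20 | (1R)‑1‑[(2R,3R)‑2‑[(1Z)‑2‑iodoprop‑1‑en‑1‑yl]‑4‑methylidene‑5‑oxooxolan‑3‑yl]‑2‑[(2S,3R)‑2‑methyl‑3‑(2‑oxoethyl)oxiran‑2‑yl]ethyl 2‑methylprop‑2‑enoate | I/C(C)=C\[C@@H]1OC(=O)C(=C)[C@@H]1[C@H](OC(=O)C(C)=C)C[C@]2(C)O[C@@H]2CC=O | intermediate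
21 | alkenylchromium(III) dichloride from 20 (Cr in place of I) | Cl[Cr](Cl)/C(C)=C\[C@@H]1OC(=O)C(=C)[C@@H]1[C@H](OC(=O)C(C)=C)C[C@]2(C)O[C@@H]2CC=O | intermediate
22 | (1R,3S,4Z,6S,7R,8R,10S)‑1,10‑epoxy‑3‑hydroxy‑8‑(2‑methylprop‑2‑enoyloxy)germacra‑4,11(13)‑dien‑12,6‑olide | C=C(C)C(=O)O[C@@H]1C[C@]2(C)O[C@@H]2C[C@H](O)/C(C)=C\[C@@H]2OC(=O)C(=C)[C@@H]21 | intermediate
23 | (1R,3S,4Z,6S,7R,8R,10S)‑3‑acetoxy‑1,10‑epoxy‑8‑(2‑methylprop‑2‑enoyloxy)germacra‑4,11(13)‑dien‑12,6‑olide (CNP0267696.1) | C=C(C)C(=O)O[C@@H]1C[C@]2(C)O[C@@H]2C[C@H](OC(C)=O)/C(C)=C\[C@@H]2OC(=O)C(=C)[C@@H]21 | target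

**Step count and risks**

Total step count: 16. Longest linear sequence: 14 steps (steps 1–6 and 9–16); steps 7–8 form a two‑step side branch.

Steps most likely to fail:

Step 9. What may go wrong: the allylindium may add to the wrong face with respect to the C8 stereocentre, or unselectively, and the β‑iodoenal may lose its Z geometry by halide addition–elimination in the aqueous medium. The fallback sets out from bromide 10. Palladium‑catalysed borylation (B2pin2, Pd2(dba)3, KOAc, DMSO) should give methyl (2E,4R,6Z)‑4‑[(tert‑butyldimethylsilyl)oxy]‑9‑[(4‑methoxybenzyl)oxy]‑6‑methyl‑2‑[(4,4,5,5‑tetramethyl‑1,3,2‑dioxaborolan‑2‑yl)methyl]nona‑2,6‑dienoate F1. This is added to aldehyde 13 in toluene at low temperature under a chiral BINOL‑phosphoric acid catalyst. In this halide‑free, closed‑chair allylboration the catalyst chooses the aldehyde face and the fixed olefin geometry gives the syn adduct 14; acid lactonisation then returns to the route at 15.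

Step 15. What may go wrong: the aldehyde may be attacked on both faces if the ring‑closing transition state is loose enough to escape the allylic‑strain and tether control, giving C3 epimers. The fallback sets out from 22 as its C3 epimer mixture. Dess–Martin oxidation gives the macrocyclic Z enone (1R,4Z,6S,7R,8R,10S)‑1,10‑epoxy‑8‑(2‑methylprop‑2‑enoyloxy)‑3‑oxogermacra‑4,11(13)‑dien‑12,6‑olide F2. Reagent‑controlled CBS reduction ((R)‑Me‑CBS, catecholborane, −78 °C, the α‑branched alkenyl carbon acting as the large group) should then return the 3S alcohol 22.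

Step 12. What may go wrong: facial control on this Z‑trisubstituted olefin may be incomplete, and the acrylate‑type esters may suffer slow hydrolysis or conjugate addition in the pH 10.5 oxidant medium. The fallback sets out from 17. The PMB ether is removed first (DDQ, buffered CH2Cl2) to give the primary homoallylic alcohol (1R,3Z)‑6‑hydroxy‑1‑[(2R,3R)‑2‑[(1Z)‑2‑iodoprop‑1‑en‑1‑yl]‑4‑methylidene‑5‑oxooxolan‑3‑yl]‑3‑methylhex‑3‑en‑1‑yl 2‑methylprop‑2‑enoate F3. The oxirane is then installed by hydroxyl‑directed vanadium catalysis with a chiral bishydroxamic acid ligand and cumene hydroperoxide in toluene; this is neutral and non‑aqueous, and only the olefin reachable from the vanadate ester reacts. The sequence rejoins the route at 19, skipping 18.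

Further compounds
F1 | step 9 | methyl (2E,4R,6Z)‑4‑[(tert‑butyldimethylsilyl)oxy]‑9‑[(4‑methoxybenzyl)oxy]‑6‑methyl‑2‑[(4,4,5,5‑tetramethyl‑1,3,2‑dioxaborolan‑2‑yl)methyl]nona‑2,6‑dienoate | CC1(C)OB(C/C(C(=O)OC)=C\[C@H](O[Si](C)(C)C(C)(C)C)C/C(C)=C\CCOCc2ccc(OC)cc2)OC1(C)C
F2 | step 15 | (1R,4Z,6S,7R,8R,10S)‑1,10‑epoxy‑8‑(2‑methylprop‑2‑enoyloxy)‑3‑oxogermacra‑4,11(13)‑dien‑12,6‑olide | C=C(C)C(=O)O[C@@H]1C[C@]2(C)O[C@@H]2CC(=O)/C(C)=C\[C@@H]2OC(=O)C(=C)[C@@H]21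
F3 | step 12 | (1R,3Z)‑6‑hydroxy‑1‑[(2R,3R)‑2‑[(1Z)‑2‑iodoprop‑1‑en‑1‑yl]‑4‑methylidene‑5‑oxooxolan‑3‑yl]‑3‑methylhex‑3‑en‑1‑yl 2‑methylprop‑2‑enoate | I/C(C)=C\[C@@H]1OC(=O)C(=C)[C@@H]1[C@H](OC(=O)C(C)=C)C/C(C)=C\CCO
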